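Ask how long the chains in this flask are at the end, and split the question: the average length (the number-average degree of polymerization) is the monomer in chains divided by the chains begun, and both can be taken as fractions of the free monomer charged.

common to all: free monomer 0.050 M; initiator 0.34 mM; impurity 0.12 mM

|  | transfer agent | remark | time |
|---|---|---|---|
| Tuesday's | 1 mM | run made earlier |  |
| Sunday's | 2.2 mM | run made earlier |  |
| flask | 1.50 mM |  | 8.0 h |

| run | time / h | monomer in chains / % | free monomer / % |
|---|---|---|---|
| Tuesday's | 0.833 | 1.8 | 98.4 |
| Tuesday's | 1.50 | 2.7 | 97.3 |
| Tuesday's | 2.50 | 6.2 | 94.1 |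
| Tuesday's | 3.00 | 8.1 | 92.3 |
| Tuesday's | 4.00 | 9.3 | 88.9 |
| Tuesday's | 5.00 | 14.1 | 86.1 |
| Sunday's | 0.833 | 0.7 | 98.0 |
| Sunday's | 1.50 | 2.8 | 97.2 |
| Sunday's | 2.50 | 6.3 | 93.8 |
| Sunday's | 3.00 | 6.6 | 92.7 |
| Sunday's | 4.00 | 9.4 | 90.9 |
| Sunday's | 5.00 | 12.4 | 88.1 |

(readings scatter by 0.5 percentage points)

- the average divides the monomer in chains by the number of chains begun, living and dead together
- the earlier runs do not show the number of chains; that part of a forecast is a guess

1. average number of monomer units in a chain (chains begun, living or dead) at 8.0 h
2. part of the free monomer that has reacted at 8.0 h

Turn the transfer agent first. By hand, suppose it stops a growing chain and starts none: it then adds no chain and may slow the reaction a little. Tuesday's run, with 1 mM, keeps 86.1% of its free monomer at 5.00 h, and Sunday's run, with 2.2 mM, keeps 88.1%. The flask's 1.50 mM lies between them, so take the mean loss at that time, 12.9%.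

Turn the time next. By hand, a straight loss doubles when the time doubles, and from 2.50 h to 5.00 h the mean loss does grow to twice its value. Carried on to 8.0 h, my own reckoning gives 20.6%.

Turn the initiator and impurity last. Both runs hold them at the flask's charges, so the two runs differ in neither. By hand, let each initiator begin one chain and each impurity destroy one initiator. Then 0.440% is my chain budget, the initiator charge less the impurity charge over the free monomer charge.

Divide in powers of ten: −0.686 less −2.36 leaves 1.67, so I expect about 46.9. The forecast gives an average length of 6.5 and a conversion of 20%, and says of its chains: “The chain count is a guess”. We stand close on conversion and apart on length.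

The flask gives an average length of 47.8 and a conversion of 20.6%.

    free monomer + initiator → living end + monomer in chains (k = 11.0 /M/h)
    free monomer + living end → monomer in chains + living end, rate k2*[living end]*[free monomer] (k = 240 /M/h)
    living end + transfer agent → dead chain (kL = 82.0 /M/h)
    initiator + impurity → spent initiator (k = 23000 /M/h)

At 8.00 h, living ends and dead chains together make 0.432% of the free monomer charged, beside the budget of 0.440%. Now raise the initiator to 8.5 × 10⁻⁴ M in a neighbouring flask: its budget becomes 1.46%, and its conversion of 53.0% divided by that budget gives 36.3, while the neighbouring flask itself stands at 37.9.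

(The runs are calculated on assumed constants; the scatter is artificial.)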